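**Retrosynthetic overview**
- Key step, made last: the 5,6-diol is cut at its two C–O bonds. A hydroxyl-directed syn-osmylation of a (5Z)-allylic alcohol forms C5–O and C6–O and sets C5 and C6 from C7.
- C7–C8: a fluoride-promoted, open-transition-state aldol between the silyloxycyclopentadiene of a bromo-hydroxy-cyclopentenone and an achiral (Z)-enal sets C7 and C8 from C12.
- The cyclopentenone is the only ring that is built. It comes from a 2,3,5-trisubstituted furan by a catalytic asymmetric oxa-Piancatelli rearrangement, in which water forms the C12–O bond and C12 is set.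
- The furan comes from 3-bromofuran, formaldehyde and (2Z,5Z)-octadienyl bromide (1-bromopent-2-yne + propargyl alcohol); the enal comes from methyl hex-5-enoate and cis-butenediol.

Assumption: carbon labels follow prostanoid numbering (C1 = ester carbon, ring = C8–C12, C13–C20 = octadienyl chain); the catalyst antipode that gives (S)-11 in step 6 is fixed in a first test run.

**Step 1**
Reactants: 1 1-bromopent-2-yne; 2 prop-2-yn-1-ol
Product: 3 octa-2,5-diyn-1-ol
Conditions: CuI (1 equiv), NaI, K2CO3, DMF, 20 °C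
Reagents that add atoms: none
Why: Copper-mediated sp–sp3 coupling of a terminal alkyne with a propargylic bromide (copper acetylide displacement) gives the skipped diyne without touching the free alcohol; no stereocentre is formed.

**Step 2**
Reactants: 3 octa-2,5-diyn-1-ol
Product: 4 (2Z,5Z)-octa-2,5-dien-1-ol
Conditions: H2 (1 atm), Ni(OAc)2·4H2O/NaBH4 (gives Ni2B, 10 mol%), ethylenediamine, EtOH, 20 °C
Reagents that add atoms: none
Why: Nickel boride/ethylenediamine semi-hydrogenation adds H2 syn to each alkyne and stops at the alkene, so both double bonds are Z.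

**Step 3**
Reactants: 4 (2Z,5Z)-octa-2,5-dien-1-ol
Product: 5 (2Z,5Z)-1-bromoocta-2,5-diene
Conditions: CBr4, PPh3, CH2Cl2, 0 °C
Reagents that add atoms: carbon tetrabromide BrC(Br)(Br)Br
Why: Appel bromination converts the primary allylic alcohol to the bromide under neutral conditions, without allylic shift or Z/E scrambling.

**Step 4**
Reactants: 6 3-bromofuran
Product: 8 (3-bromofuran-2-yl)methanol, via 3-bromo-2-lithiofuran 7 (not isolated)
Conditions: LiN(iPr)2, THF, −78 °C; paraformaldehyde, −78 to 20 °C; H2O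
Reagents that add atoms: formaldehyde (as paraformaldehyde) C=O
Why: Deprotonation–hydroxymethylation: the amide base removes the most acidic furan proton (C2, flanked by O and Br) without bromine–lithium exchange, and the furyllithium adds to formaldehyde.

**Step 5**
Reactants: 8 (3-bromofuran-2-yl)methanol; 5 (2Z,5Z)-1-bromoocta-2,5-diene
Product: 10 [3-bromo-5-[(2Z,5Z)-octa-2,5-dien-1-yl]furan-2-yl]methanol, via dilithiated furan 9 (not isolated)
Conditions: LiN(iPr)2 (2.2 equiv), THF, −78 to −40 °C; then 5, −78 to −20 °C; H2O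
Reagents that add atoms: none
Why: Lithiation–alkylation: after alkoxide formation the base deprotonates the only free α-position (C5), and the 5-furyllithium displaces the primary allylic bromide by SN2, so both Z-alkenes are kept.

**Step 6**
Reactants: 10 [3-bromo-5-[(2Z,5Z)-octa-2,5-dien-1-yl]furan-2-yl]methanol
Product: 11 (4S)-2-bromo-4-hydroxy-4-[(2Z,5Z)-octa-2,5-dien-1-yl]cyclopent-2-en-1-one
Conditions: enantiopure IDPi (N-triflyl imidodiphosphorimidate on two 3,3′-bis[3,5-bis(trifluoromethyl)phenyl]-BINOL units, 5 mol%), H2O (5 equiv), CHCl3, 40 °C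
Reagents that add atoms: water O
Why: Proposed new method: a confined, very strong chiral Brønsted acid ionises the primary furfuryl alcohol, water adds to furan C5 (new C12–O bond), the hemiketal opens to a dihydroxypentadienyl cation that stays ion-paired and hydrogen-bonded to the chiral anion, and the conrotatory 4π closure (C8–C12) then proceeds with one helical sense to set C12 as S and place Br at C10; the closest known reactions are chiral phosphoric acid-catalysed aza-Piancatelli rearrangements and IDPi-catalysed asymmetric Nazarov cyclisations, neither shown with water, a primary carbinol or a quaternary carbinol product.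

**Step 7**
Reactants: 12 methyl hex-5-enoate; 13 (2Z)-but-2-ene-1,4-diol
Product: 14 methyl (5Z)-7-hydroxyhept-5-enoate
Conditions: Ru(=CH-C6H4-2-OiPr)(SIMes)(3,6-dichlorobenzene-1,2-dithiolate) (5 mol%), 13 in excess, THF, 22 °C
Reagents that add atoms: none
Why: Stereoretentive (Z-selective) olefin cross-metathesis with a ruthenium dithiolate carbene transfers the Z-geometry of the diol to the new allylic alcohol.

**Step 8**
Reactants: 14 methyl (5Z)-7-hydroxyhept-5-enoate
Product: 15 methyl (5Z)-7-oxohept-5-enoate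
Conditions: Dess–Martin periodinane, pyridine, CH2Cl2, 0 °C; used crude at once
Reagents that add atoms: none
Why: Buffered Dess–Martin oxidation gives the (Z)-enal without acid- or base-induced Z-to-E isomerisation.

**Step 9**
Reactants: 11 (4S)-2-bromo-4-hydroxy-4-[(2Z,5Z)-octa-2,5-dien-1-yl]cyclopent-2-en-1-one
Product: 16 (5S)-2-bromo-5-[(2Z,5Z)-octa-2,5-dien-1-yl]-3,5-bis(trimethylsilyloxy)cyclopenta-1,3-diene
Conditions: Me3SiOTf (2.3 equiv), Et3N, CH2Cl2, 0 °C; pentane, filtration, used crude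
Reagents that add atoms: trimethylsilyl trifluoromethanesulfonate C[Si](C)(C)OS(=O)(=O)C(F)(F)F
Why: Soft enolisation–silylation caps the tertiary alcohol and silylates the only enolisable position (C8), giving a 5,5-disubstituted silyloxycyclopentadiene that cannot undergo 1,5-hydrogen shifts; C12 is untouched.

**Step 10**
Reactants: 16 (5S)-2-bromo-5-[(2Z,5Z)-octa-2,5-dien-1-yl]-3,5-bis(trimethylsilyloxy)cyclopenta-1,3-diene; 15 methyl (5Z)-7-oxohept-5-enoate
Product: 18 methyl (5Z,7R,8R,12S,14Z,17Z)-10-bromo-7-hydroxy-9-oxo-12-(trimethylsilyloxy)prosta-5,10,14,17-tetraen-1-oate, via bis-silyl aldol adduct 17 (not isolated)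
Conditions: [(Me2N)3S][Me3SiF2] (10 mol%), THF, −78 °C; then citric acid, MeOH, 0 °C
Reagents that add atoms: none
Why: Fluoride-catalysed Mukaiyama-type aldol through a naked enolate and an open antiperiplanar transition state: the aldehyde attacks C8 on the face carrying the small C12 oxygen (away from the octadienyl CH2, the same oxygen-syn preference as 5-alkoxycyclopentadienes) and its alkenyl group sits gauche to H8 rather than to quaternary C12, giving the 7,8-syn adduct with the side chain cis to the C12 oxygen; mild acidic methanolysis then frees only the secondary silyl ether.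

**Step 11**
Reactants: 18 methyl (5Z,7R,8R,12S,14Z,17Z)-10-bromo-7-hydroxy-9-oxo-12-(trimethylsilyloxy)prosta-5,10,14,17-tetraen-1-oate
Product: 20 methyl (5S,6S,7S,8R,12S,14Z,17Z)-10-bromo-5,6,7,12-tetrahydroxy-9-oxoprosta-10,14,17-trien-1-oate, via osmate ester 19 (not isolated)
Conditions: OsO4 (1.05 equiv), TMEDA (1.1 equiv), CH2Cl2, −78 °C; then HCl, MeOH, 20 °C
Reagents that add atoms: osmium tetroxide O=[Os](=O)(=O)=O
Why: Hydroxyl-directed (Donohoe-type) syn-dihydroxylation: OsO4·TMEDA hydrogen-bonds to the only free hydroxyl (C7) and, with C7–H eclipsing the Z-alkene (1,3-allylic strain), is delivered to the OH face anti to the ring, so C6–O is threo to C7–O and suprafacial addition to the Z-alkene makes C5/C6 erythro (5S,6S); the silylated C12 oxygen cannot direct the reagent to the two remote Z-alkenes or the bromoenone, and HCl/MeOH cleaves the osmate ester and the tertiary silyl ether.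

**Compound list**
1 | 1-bromopent-2-yne | CCC#CCBr | starting material
2 | prop-2-yn-1-ol | C#CCO | starting material
3 | octa-2,5-diyn-1-ol | CCC#CCC#CCO | intermediate
4 | (2Z,5Z)-octa-2,5-dien-1-ol | CC/C=C\C/C=C\CO | intermediate
5 | (2Z,5Z)-1-bromoocta-2,5-diene | CC/C=C\C/C=C\CBr | intermediate
6 | 3-bromofuran | Brc1ccoc1 | starting material
7 | 3-bromo-2-lithiofuran | [Li]c1occc1Br | intermediate
8 | (3-bromofuran-2-yl)methanol | OCc1occc1Br | intermediate
9 | lithium (3-bromo-5-lithiofuran-2-yl)methanolate (dilithiated furan) | [Li]OCc1oc([Li])cc1Br | intermediate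
10 | [3-bromo-5-[(2Z,5Z)-octa-2,5-dien-1-yl]furan-2-yl]methanol | CC/C=C\C/C=C\Cc1cc(Br)c(CO)o1 | intermediate
11 | (4S)-2-bromo-4-hydroxy-4-[(2Z,5Z)-octa-2,5-dien-1-yl]cyclopent-2-en-1-one | CC/C=C\C/C=C\C[C@@]1(O)C=C(Br)C(=O)C1 | intermediate
12 | methyl hex-5-enoate | C=CCCCC(=O)OC | starting material
13 | (2Z)-but-2-ene-1,4-diol | OC/C=C\CO | starting material
14 | methyl (5Z)-7-hydroxyhept-5-enoate | OC/C=C\CCCC(=O)OC | intermediate
15 | methyl (5Z)-7-oxohept-5-enoate | O=C/C=C\CCCC(=O)OC | intermediate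
16 | (5S)-2-bromo-5-[(2Z,5Z)-octa-2,5-dien-1-yl]-3,5-bis(trimethylsilyloxy)cyclopenta-1,3-diene | CC/C=C\C/C=C\C[C@@]1(O[Si](C)(C)C)C=C(Br)C(O[Si](C)(C)C)=C1 | intermediate
17 | methyl (5Z,7R,8R,12S,14Z,17Z)-10-bromo-9-oxo-7,12-bis(trimethylsilyloxy)prosta-5,10,14,17-tetraen-1-oate | CC/C=C\C/C=C\C[C@@]1(O[Si](C)(C)C)C=C(Br)C(=O)[C@@H]1[C@H](O[Si](C)(C)C)/C=C\CCCC(=O)OC | intermediate
18 | methyl (5Z,7R,8R,12S,14Z,17Z)-10-bromo-7-hydroxy-9-oxo-12-(trimethylsilyloxy)prosta-5,10,14,17-tetraen-1-oate | CC/C=C\C/C=C\C[C@@]1(O[Si](C)(C)C)C=C(Br)C(=O)[C@@H]1[C@H](O)/C=C\CCCC(=O)OC | intermediate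
19 | cyclic O5,O6-osmate ester, OsO2(TMEDA) diolate, of methyl (5S,6S,7S,8R,12S,14Z,17Z)-10-bromo-5,6,7-trihydroxy-9-oxo-12-(trimethylsilyloxy)prosta-10,14,17-trien-1-oate | CC/C=C\C/C=C\C[C@@]1(O[Si](C)(C)C)C=C(Br)C(=O)[C@@H]1[C@H](O)[C@@H](O[Os-2]3(=O)(=O)([N+](C)(C)CC[N+]3(C)C)O2)[C@@H]2CCCC(=O)OC | intermediate
20 | methyl (5S,6S,7S,8R,12S,14Z,17Z)-10-bromo-5,6,7,12-tetrahydroxy-9-oxoprosta-10,14,17-trien-1-oate (CNP0143456.1) | CC/C=C\C/C=C\C[C@@]1(O)C=C(Br)C(=O)[C@@H]1[C@H](O)[C@@H](O)[C@@H](O)CCCC(=O)OC | target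

**Step count and risks**

Total: 11 steps. Longest linear sequence: 8 steps (1, 2, 3, 5, 6, 9, 10, 11).

Step 6 (the proposed asymmetric oxa-Piancatelli) is the most likely to fail: a primary furfuryl alcohol is hard to ionise, oligomeric ethers can form, and the enantio-induction is unproven. The fallback uses known chemistry and sets out from 10. The classical aqueous oxa-Piancatelli rearrangement (ZnCl2, dioxane/H2O, 80 °C) gives racemic 2-bromo-4-hydroxy-4-[(2Z,5Z)-octa-2,5-dien-1-yl]cyclopent-2-en-1-one F1. Preparative chromatography on a chiral stationary phase (amylose tris(3,5-dimethylphenylcarbamate), supercritical CO2/MeOH) then separates the enantiomers. The (4R)-2-bromo-4-hydroxy-4-[(2Z,5Z)-octa-2,5-dien-1-yl]cyclopent-2-en-1-one F2 is set aside and the route is rejoined at 11.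

Step 10 (aldol) is the second risk: the (Z)-enal can isomerise or undergo conjugate addition, and both the facial and the syn/anti selectivity rest on an open transition state. The fallback sets out from 16 and replaces the enal by a rod-shaped, non-isomerisable ynal. Methyl 7-oxohept-5-ynoate F3 is made by MnO2 oxidation of purchased methyl 7-hydroxyhept-5-ynoate. The same fluoride-catalysed aldol gives in the flask methyl (7S,8R,12S,14Z,17Z)-10-bromo-9-oxo-7,12-bis(trimethylsilyloxy)prosta-10,14,17-trien-5-yn-1-oate F4. Citric acid/MeOH then gives methyl (7S,8R,12S,14Z,17Z)-10-bromo-7-hydroxy-9-oxo-12-(trimethylsilyloxy)prosta-10,14,17-trien-5-yn-1-oate F5. Semi-hydrogenation of the propargylic alkyne (H2, Pd/CaCO3 poisoned with Pb(OAc)2, quinoline, EtOAc, 0 °C) rejoins the route at 18.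

Step 11 (directed osmylation) is the third risk: the stoichiometric oxidant may also attack the two remote Z-alkenes. The fallback carries the ω-chain as a latent diyne, which osmium tetroxide does not touch. It sets out from 3 and comes back at 20.
- Appel bromination of 3 gives 1-bromoocta-2,5-diyne F6.
- Alkylation of dilithiated furan 9 with it gives [3-bromo-5-(octa-2,5-diyn-1-yl)furan-2-yl]methanol F7.
- The rearrangement of step 6 gives (4S)-2-bromo-4-hydroxy-4-(octa-2,5-diyn-1-yl)cyclopent-2-en-1-one F8.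
- Silylation as in step 9 gives (5S)-2-bromo-5-(octa-2,5-diyn-1-yl)-3,5-bis(trimethylsilyloxy)cyclopenta-1,3-diene F9.
- The aldol of step 10 with 15 gives in the flask methyl (5Z,7R,8R,12S)-10-bromo-9-oxo-7,12-bis(trimethylsilyloxy)prosta-5,10-diene-14,17-diyn-1-oate F10, and after citric acid/MeOH methyl (5Z,7R,8R,12S)-10-bromo-7-hydroxy-9-oxo-12-(trimethylsilyloxy)prosta-5,10-diene-14,17-diyn-1-oate F11.
- Osmylation as in step 11 gives in the flask the cyclic O5,O6-osmate ester (OsO2(TMEDA) diolate) of the diynyl triol F12, and after HCl/MeOH methyl (5S,6S,7S,8R,12S)-10-bromo-5,6,7,12-tetrahydroxy-9-oxoprost-10-ene-14,17-diyn-1-oate F13.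
- Nickel boride semi-hydrogenation as in step 2 turns both alkynes into Z-alkenes and returns to 20.

**Further compounds**
F1 | step 6 | racemic 2-bromo-4-hydroxy-4-[(2Z,5Z)-octa-2,5-dien-1-yl]cyclopent-2-en-1-one | CC/C=C\C/C=C\CC1(O)C=C(Br)C(=O)C1
F2 | step 6 | (4R)-2-bromo-4-hydroxy-4-[(2Z,5Z)-octa-2,5-dien-1-yl]cyclopent-2-en-1-one | CC/C=C\C/C=C\C[C@]1(O)C=C(Br)C(=O)C1
F3 | step 10 | methyl 7-oxohept-5-ynoate | O=CC#CCCCC(=O)OC
F4 | step 10 | methyl (7S,8R,12S,14Z,17Z)-10-bromo-9-oxo-7,12-bis(trimethylsilyloxy)prosta-10,14,17-trien-5-yn-1-oate | CC/C=C\C/C=C\C[C@@]1(O[Si](C)(C)C)C=C(Br)C(=O)[C@@H]1[C@H](O[Si](C)(C)C)C#CCCCC(=O)OC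
F5 | step 10 | methyl (7S,8R,12S,14Z,17Z)-10-bromo-7-hydroxy-9-oxo-12-(trimethylsilyloxy)prosta-10,14,17-trien-5-yn-1-oate | CC/C=C\C/C=C\C[C@@]1(O[Si](C)(C)C)C=C(Br)C(=O)[C@@H]1[C@H](O)C#CCCCC(=O)OC
F6 | step 11 | 1-bromoocta-2,5-diyne | CCC#CCC#CCBr
F7 | step 11 | [3-bromo-5-(octa-2,5-diyn-1-yl)furan-2-yl]methanol | CCC#CCC#CCc1cc(Br)c(CO)o1
F8 | step 11 | (4S)-2-bromo-4-hydroxy-4-(octa-2,5-diyn-1-yl)cyclopent-2-en-1-one | CCC#CCC#CC[C@@]1(O)C=C(Br)C(=O)C1
F9 | step 11 | (5S)-2-bromo-5-(octa-2,5-diyn-1-yl)-3,5-bis(trimethylsilyloxy)cyclopenta-1,3-diene | CCC#CCC#CC[C@@]1(O[Si](C)(C)C)C=C(Br)C(O[Si](C)(C)C)=C1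
F10 | step 11 | methyl (5Z,7R,8R,12S)-10-bromo-9-oxo-7,12-bis(trimethylsilyloxy)prosta-5,10-diene-14,17-diyn-1-oate | CCC#CCC#CC[C@@]1(O[Si](C)(C)C)C=C(Br)C(=O)[C@@H]1[C@H](O[Si](C)(C)C)/C=C\CCCC(=O)OC
F11 | step 11 | methyl (5Z,7R,8R,12S)-10-bromo-7-hydroxy-9-oxo-12-(trimethylsilyloxy)prosta-5,10-diene-14,17-diyn-1-oate | CCC#CCC#CC[C@@]1(O[Si](C)(C)C)C=C(Br)C(=O)[C@@H]1[C@H](O)/C=C\CCCC(=O)OC
F12 | step 11 | cyclic O5,O6-osmate ester, OsO2(TMEDA) diolate, of methyl (5S,6S,7S,8R,12S)-10-bromo-5,6,7-trihydroxy-9-oxo-12-(trimethylsilyloxy)prost-10-ene-14,17-diyn-1-oate | CCC#CCC#CC[C@@]1(O[Si](C)(C)C)C=C(Br)C(=O)[C@@H]1[C@H](O)[C@@H](O[Os-2]3(=O)(=O)([N+](C)(C)CC[N+]3(C)C)O2)[C@@H]2CCCC(=O)OC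
F13 | step 11 | methyl (5S,6S,7S,8R,12S)-10-bromo-5,6,7,12-tetrahydroxy-9-oxoprost-10-ene-14,17-diyn-1-oate | CCC#CCC#CC[C@@]1(O)C=C(Br)C(=O)[C@@H]1[C@H](O)[C@@H](O)[C@@H](O)CCCC(=O)OC
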